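## The problem

(+)-8-Methoxyisolariciresinol (13) is a 1-aryltetralin. Ring A is a pentasubstituted benzene (6-OMe, 7-OH, 8-OMe, hydrogen only at C5) fused through C4a and C8a to a saturated ring B with three contiguous, all-trans stereocentres: C1 (S, 4-hydroxy-3-methoxyphenyl), C2 (R, CH2OH) and C3 (R, CH2OH). The C1 aryl group lies peri to the C8 methoxyl, so whichever bond is made at C1 is made against crowding. Only one centre needs an outside source of chirality. C2 can set C1, because ring closure at C1 places the aryl group trans to the C2 substituent, and C2 can set C3, because a CH2OH group on C2 can steer hydrogen onto one face of a C3=C4 double bond. The sensitive features are the two free phenols (easily oxidised), the doubly benzylic C1–H para to a phenol (lost under oxidising conditions), and any 1,2-dihydronaphthalene intermediate, which aromatises readily and, as a p-hydroxycinnamyl alcohol, ionises in acid. The feature that opens the key step is that 13 is a dimer of two C6C3 units: a guaiacyl unit (pendant ring, C1, C2 and its carbinol) and a syringyl unit (ring A, C4, C3 and its carbinol), joined by C2–C3 and C1–C8a. Each phenol is para to its side chain (pendant OH para to C1, 7-OH para to C4a), so each unit can pass through a quinone methide, and C8a is ortho to the C8 methoxyl and para to the C6 methoxyl, which makes it the natural nucleophile toward C1.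

## Retrosynthesis

**13 from 12.** The last centre, C3, is removed first: taking the C3 and C4 hydrogens off 13 gives the 1,2-dihydronaphthalene-2,3-dimethanol 12 with a C3=C4 double bond. No skeletal bond is cut, but 12 has one stereocentre fewer and has the unsaturation pattern that an oxidative dimerisation of cinnamates delivers. Setting C3 at the ester stage would rest on steric approach or on equilibration. At the diol stage the C2 carbinol can bind a cationic hydrogenation catalyst and deliver hydrogen to its own face. The forward step must add hydrogen to C3 cis to the C2 carbinol without cleaving the allylic C–O bond.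

**12 from 11.** The two CH2OH groups of 12 are traced back to ester carbonyls, both bound to one molecule of enantiopure threo-hydrobenzoin 5, which gives the eight-membered dilactone 11. The skeleton is unchanged, but the two carbinol carbons become the handle that holds a chiral tether across C2–C3. Separate alkyl esters or separate auxiliaries on each acid would give no control over which two acids pair. The forward reduction must take both lactone carbonyls to the alcohols in the 1,2-sense, leave C3=C4 and C2 alone, and return 5.

**11 from 8.** The key cut removes C2–C3 and C1–C8a together and opens ring B and the dilactone ring, leading to the mixed ferulate–sinapate diester 8 of 5. Cutting at C1–aryl, at C1–C2/C3–C4 or through ring A instead leaves precursors whose oxygenation pattern or stereocentres have to be built separately; this cut leaves two natural cinnamates that already carry every oxygen of 13. The forward step asks for four things of one oxidation: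
- both phenols are oxidised and the two radicals pair within the molecule;
- they pair at the carbons alpha to the esters (through the bis(quinone methide) 9);
- ring B is closed by the syringyl ring and not the guaiacyl ring (through the styrene phenol 10);
- one face is chosen at C2.

The tether answers the first, second and fourth demands, and the electronic difference between the two rings answers the third. Because any C2 epimer of 11 is a diastereomer, the enantiomeric purity of 13 does not depend on perfect induction.

**8 from 1, 3 and 5.** The four ester and aryl acetate C–O bonds are cut in turn. Bisphenol 8 comes from its diacetate 7, 7 from monoester 6 and 4-O-acetylsinapic acid 4, 6 from 4-O-acetylferulic acid 2 and diol 5, and the acetylated acids from ferulic acid 1 and sinapic acid 3. Acetates are chosen because the acids cannot be coupled with free phenols and aryl acetates can be removed in the presence of cinnamate esters. The forward steps are routine acylations, and the C2 symmetry of 5 means that monoacylation has no regiochemical question.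

## Roads not taken

**Alternative 1:** The cut is through C1–C2 and C3–C4. Ring B would be formed by photoenolisation of the ortho-methylbenzophenone A1 under near-UV light and [4+2] addition of the resulting diene to the chiral fumarate A2, used as the enantiomer that gives the 1-hydroxy-1-aryltetralin diester A3.
- Merits: two C–C bonds and ring B form in one step of a well-known type, and the 2,3-trans relation comes directly from the (E)-geometry of A2, so no late hydrogenation is needed. A1 is an ordinary diaryl ketone.
- Weak points: both phenols must travel as benzyl ethers. A3 carries a tertiary benzylic hydroxyl at C1 that must be replaced by hydrogen with the right configuration; this passes through a diarylmethyl cation, where elimination toward C2 competes. The menthyl groups of A2 control the dienophile face well only under Lewis acid chelation, which does not fit a photoenol, so the absolute induction is as open as in the chosen plan.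
- Comparison: in precedent for the ring-forming event, and in fixing C3 at once, this road is the stronger one. The chosen plan sets against it free phenols in the end game, C1 formed directly as C–H, an auxiliary that sits in a ring next to the new centre and is recovered, and a comparable step count without deoxygenation or deprotection.

**Alternative 2:** The cut removes both aryl bonds of C1 (C1–C8a and C1–aryl). A Lewis acid would make the aldehyde A4 cyclise onto its syringyl ring, and the benzylic cation formed from the resulting carbinol would be captured by guaiacol A5, giving the bis(pivalate) A6.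
- Merits: the pendant ring is introduced as the cheapest possible reagent, C1 is set last under control of C2, and the end game is very short.
- Weak points: A4 holds C2 and C3 on an open chain, and building them syn and enantiopure by auxiliary chemistry is where the steps go. The aldehyde alpha-centre can epimerise, and the cation can lose the C2 proton instead of being captured. A5 can react para to hydroxyl, para to methoxyl or ortho, giving regioisomeric pendant rings that would be hard to separate.
- Comparison: for absolute stereocontrol this road rests on established auxiliary chemistry and is safer on that count. The chosen plan sets against it a shorter sequence and a pendant ring that arrives with its substitution fixed.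

**Alternative 3:** The cut is through ring A (C4a–C5 and C8–C8a). Stille coupling of the cyclohexenylstannane A7 with the chlorocyclobutenone A8 under zerovalent palladium catalysis, then electrocyclic ring opening and six-electron ring closure on warming, would give the phenol A9.
- Merits: the arene is built regiospecifically under mild, neutral conditions, and the union is convergent.
- Weak points: A9 carries the hydroxyl at C8 and methoxyls at C6 and C7, whereas 13 needs 7-OH with 6,8-OMe. Methylation at O8 and selective demethylation at O7, in the presence of the pendant methoxyl, would have to follow. All three stereocentres sit in A7, a trisubstituted cyclohexene whose enantioselective synthesis is a multistep problem of its own. Tin reagents and benzyl ethers add further operations.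
- Comparison: each single step is on firmer ground than the oxidative cascade, and the regiochemistry of ring A is certain where the chosen plan relies on an electronic bias. The route would, however, be roughly twice as long and ends on the wrong phenol pattern; the chosen plan takes ring A ready-made from 3.

Key step: step 6

Assumption: induction by the tether rests on the twist-boat model given under step 6; the model is unproven, and 5 is defined as the antipode that gives the 2R centre.

Step 1
Reactants: 1 ferulic acid
Product: 2 4-O-acetylferulic acid
Conditions: Ac2O, pyridine, DMAP (cat.), rt; then H2O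
Reagents that add atoms: acetic anhydride, CC(=O)OC(C)=O
Why: Phenol O-acetylation; the mixed anhydride formed at the carboxyl group is hydrolysed on aqueous work-up, so only the aryl acetate remains.

Step 2
Reactants: 3 sinapic acid
Product: 4 4-O-acetylsinapic acid
Conditions: Ac2O, pyridine, DMAP (cat.), rt; then H2O
Reagents that add atoms: acetic anhydride, CC(=O)OC(C)=O
Why: The same phenol O-acetylation; the hindered 2,6-dimethoxyphenol is acylated under DMAP catalysis.

Step 3
Reactants: 2 4-O-acetylferulic acid; 5 threo-hydrobenzoin (3 equiv, enantiomer giving (1S,2R)-11)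
Product: 6 threo-2-hydroxy-1,2-diphenylethyl 4-O-acetylferulate
Conditions: EDC·HCl, DMAP (cat.), CH2Cl2, 0 °C to rt
Reagents that add atoms: none
Why: Steglich esterification; the excess of the C2-symmetric diol keeps diacylation low, either hydroxyl gives the same monoester, and the carbinol centres are untouched because the acyl C–O bond is the one formed. Unreacted 5 is recovered.

Step 4
Reactants: 6 threo-2-hydroxy-1,2-diphenylethyl 4-O-acetylferulate; 4 4-O-acetylsinapic acid
Product: 7 threo-1,2-diphenylethane-1,2-diyl 4-O-acetylferulate 4-O-acetylsinapate
Conditions: EDC·HCl, DMAP, CH2Cl2, rt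
Reagents that add atoms: none
Why: Second Steglich esterification of the remaining secondary hydroxyl; the configuration of the diol is retained.

Step 5
Reactants: 7 threo-1,2-diphenylethane-1,2-diyl 4-O-acetylferulate 4-O-acetylsinapate
Product: 8 threo-1,2-diphenylethane-1,2-diyl ferulate sinapate
Conditions: pyrrolidine (6 equiv), CH2Cl2, 0 °C to rt
Reagents that add atoms: none
Why: Aminolysis of aryl acetates; the phenoxide is a far better leaving group than the benzylic alkoxide, so the two cinnamate esters should survive.

Step 6
Reactants: 8 threo-1,2-diphenylethane-1,2-diyl ferulate sinapate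
Product: 11 hydrobenzoin-tethered (1S,2R)-1-aryl-1,2-dihydronaphthalene-2,3-dicarboxylate dilactone, via bis(quinone methide) dilactone 9 (not isolated), via styrene phenol quinone methide 10 (not isolated)
Conditions: FeCl3·6H2O (2.2 equiv, added over 6 h), acetone–H2O 9:1, 1 mM in 8, Ar, rt
Reagents that add atoms: none
Why: Proposed new method: FeCl3 takes one electron and one proton from each phenol of 8, and the two phenoxyl radicals, which carry spin density on the carbons alpha to the ester carbonyls, recombine within the molecule to form C2–C3 and the eight-membered bis(quinone methide) dilactone 9. In the acidic medium the more basic syringyl quinone methide is protonated on oxygen and loses the C3 hydrogen to give the (E)-styrene phenol 10, whose ring carbon C8a then adds to the exocyclic carbon C1 of the more electrophilic guaiacyl quinone methide, closing ring B and restoring both phenols. The closest known reaction type is the dimerisation of sinapate esters by FeCl3 or by peroxidase to 1-aryl-1,2-dihydronaphthalene-2,3-dicarboxylates; the cross-pairing of two different cinnamates on a diol tether and its asymmetric induction are without precedent, the nearest geometric analogy being the head-to-head photodimerisation of cinnamates held on 1,2-diols. The eight-membered ring closes by radical–radical recombination with both quinone methide C=C bonds left outside the ring (exo mode), and ring B closes 6-exo-trig as a vinylogous Friedel–Crafts addition. C2 is set in the recombination by the two hydrobenzoin centres: in a twist-boat dilactone with the phenyl groups and both quinone methide arms pseudo-equatorial, the chosen tether enantiomer leads to 2R. C1 is set by C2, the guaiacyl ring ending trans to the C2 carboxyl and pseudo-axial, away from the C8 methoxyl, as in the untethered dimerisations. The step needs intramolecular cross-coupling (tether, 1 mM concentration, slow addition of the oxidant), 8–8 and not 8–5 or 8–O coupling (these would need cyclophanes of twelve or more ring atoms around an (E)-alkene), ring closure by ring A and not by the guaiacyl ring (C8a is activated by an ortho and a para methoxyl and meets the better electrophile), and one absolute sense (the tether; a C2 epimer is a diastereomer of 11 and is removed by chromatography before the tether is cleaved).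

Step 7
Reactants: 11 hydrobenzoin-tethered (1S,2R)-1-aryl-1,2-dihydronaphthalene-2,3-dicarboxylate dilactone
Product: 12 [(1S,2R)-7-hydroxy-1-(4-hydroxy-3-methoxyphenyl)-6,8-dimethoxy-1,2-dihydronaphthalene-2,3-diyl]dimethanol
Conditions: iBu2AlH (8 equiv), toluene–CH2Cl2, −78 to 0 °C, Ar; aq. potassium sodium tartrate
Reagents that add atoms: none
Why: Hydride reduction of both lactone carbonyls to primary alcohols, with 1,2-reduction of the conjugated C3 ester as in the reduction of ferulate and sinapate esters with free phenols to coniferyl and sinapyl alcohols. C1 and C2 are not touched, and diol 5 is released for reuse.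

Step 8
Reactants: 12 [(1S,2R)-7-hydroxy-1-(4-hydroxy-3-methoxyphenyl)-6,8-dimethoxy-1,2-dihydronaphthalene-2,3-diyl]dimethanol
Product: 13 (+)-8-methoxyisolariciresinol
Conditions: H2 (1 atm), [Ir(cod)(PCy3)(py)]PF6 (5–10 mol%), CH2Cl2, 0 °C to rt
Reagents that add atoms: none
Why: Hydroxyl-directed homogeneous hydrogenation: the cationic iridium centre binds the homoallylic C2 carbinol and delivers hydrogen to the face that this group occupies, while the pseudo-axial C1 aryl group shields the other face. Hydrogen therefore adds to C3 cis to the C2 carbinol and the C3 carbinol ends trans to it (3R); arenes and the C1 centre are not affected.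

## Compound list

1 | ferulic acid, (E)-3-(4-hydroxy-3-methoxyphenyl)prop-2-enoic acid | COc1cc(/C=C/C(=O)O)ccc1O | starting material
2 | 4-O-acetylferulic acid, (E)-3-(4-acetoxy-3-methoxyphenyl)prop-2-enoic acid | COc1cc(/C=C/C(=O)O)ccc1OC(C)=O | intermediate
3 | sinapic acid, (E)-3-(4-hydroxy-3,5-dimethoxyphenyl)prop-2-enoic acid | COc1cc(/C=C/C(=O)O)cc(OC)c1O | starting material
4 | 4-O-acetylsinapic acid, (E)-3-(4-acetoxy-3,5-dimethoxyphenyl)prop-2-enoic acid | COc1cc(/C=C/C(=O)O)cc(OC)c1OC(C)=O | intermediate
5 | threo-hydrobenzoin, threo-1,2-diphenylethane-1,2-diol (one enantiomer, drawn without stereodescriptors throughout) | OC(c1ccccc1)C(O)c1ccccc1 | starting material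
6 | threo-2-hydroxy-1,2-diphenylethyl (E)-3-(4-acetoxy-3-methoxyphenyl)prop-2-enoate | COc1cc(/C=C/C(=O)OC(c2ccccc2)C(O)c2ccccc2)ccc1OC(C)=O | intermediate
7 | threo-2-{[(E)-3-(4-acetoxy-3,5-dimethoxyphenyl)prop-2-enoyl]oxy}-1,2-diphenylethyl (E)-3-(4-acetoxy-3-methoxyphenyl)prop-2-enoate | COc1cc(/C=C/C(=O)OC(c2ccccc2)C(OC(=O)/C=C/c2cc(OC)c(OC(C)=O)c(OC)c2)c2ccccc2)ccc1OC(C)=O | intermediate
8 | threo-2-{[(E)-3-(4-hydroxy-3,5-dimethoxyphenyl)prop-2-enoyl]oxy}-1,2-diphenylethyl (E)-3-(4-hydroxy-3-methoxyphenyl)prop-2-enoate | COc1cc(/C=C/C(=O)OC(c2ccccc2)C(OC(=O)/C=C/c2cc(OC)c(O)c(OC)c2)c2ccccc2)ccc1O | intermediate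
9 | bis(quinone methide) dilactone: eight-membered cyclic diester of 5 with a (2R,3R)-2,3-disubstituted succinic acid, C2 bearing the (3-methoxy-4-oxocyclohexa-2,5-dien-1-ylidene)methyl group and C3 the (3,5-dimethoxy-4-oxocyclohexa-2,5-dien-1-ylidene)methyl group, trans | COC1=CC(=C[C@H]2C(=O)OC(c3ccccc3)C(c3ccccc3)OC(=O)[C@@H]2C=C2C=C(OC)C(=O)C(OC)=C2)C=CC1=O | intermediate
10 | styrene phenol quinone methide: eight-membered cyclic diester of 5 with (R)-3-[(3-methoxy-4-oxocyclohexa-2,5-dien-1-ylidene)methyl]-2-[(E)-4-hydroxy-3,5-dimethoxybenzylidene]succinic acid | COC1=CC(=C[C@H]2C(=O)OC(c3ccccc3)C(c3ccccc3)OC(=O)/C2=C/c2cc(OC)c(O)c(OC)c2)C=CC1=O | intermediate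
11 | (1S,2R)-7-hydroxy-1-(4-hydroxy-3-methoxyphenyl)-6,8-dimethoxy-1,2-dihydronaphthalene-2,3-dicarboxylic acid, cyclic diester with threo-1,2-diphenylethane-1,2-diol (eight-membered dilactone, C3=C4) | COc1cc([C@H]2c3c(cc(OC)c(O)c3OC)C=C3C(=O)OC(c4ccccc4)C(c4ccccc4)OC(=O)[C@H]23)ccc1O | intermediate
12 | [(1S,2R)-7-hydroxy-1-(4-hydroxy-3-methoxyphenyl)-6,8-dimethoxy-1,2-dihydronaphthalene-2,3-diyl]dimethanol | COc1cc([C@H]2c3c(cc(OC)c(O)c3OC)C=C(CO)[C@@H]2CO)ccc1O | intermediate
13 | (+)-8-methoxyisolariciresinol, [(1S,2R,3R)-7-hydroxy-1-(4-hydroxy-3-methoxyphenyl)-6,8-dimethoxy-1,2,3,4-tetrahydronaphthalene-2,3-diyl]dimethanol | COc1cc([C@H]2c3c(cc(OC)c(O)c3OC)C[C@@H](CO)[C@@H]2CO)ccc1O | target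

## Step count and risks

Total steps: 8. Longest linear sequence: 7 (steps 1, 3, 4, 5, 6, 7 and 8, from ferulic acid 1).

**Step 6 (key step, proposed new method).**
- What may go wrong: intermolecular coupling and oligomerisation may outrun the intramolecular recombination, because both esters must turn out of their preferred ester conformation before the two alpha carbons can meet. Ring closure may run through the guaiacyl ring onto the syringyl quinone methide, or both quinone methides may tautomerise so that no ring B forms. The tether may discriminate poorly between the two faces at C2. The product phenols may be oxidised further.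
- Fallback (known chemistry, sets out from 3 and comes back at 13): sinapic acid 3 is hydrogenated (H2, Pd/C, MeOH) to 3-(4-hydroxy-3,5-dimethoxyphenyl)propanoic acid F1. Williamson benzylation (BnBr, KOH, aqueous EtOH) gives 3-[4-(benzyloxy)-3,5-dimethoxyphenyl]propanoic acid F2. Acylation of (S)-4-benzyl-2-oxazolidinone through the mixed pivalic anhydride gives the N-acyl oxazolidinone F3. Evans alkylation (NaN(SiMe3)2, tert-butyl bromoacetate, THF, −78 °C) gives the (R)-configured succinate derivative F4. LiBH4 removes the auxiliary and gives the hydroxy tert-butyl ester F5, which closes under TsOH to (R)-4-[4-(benzyloxy)-3,5-dimethoxybenzyl]dihydrofuran-2(3H)-one F6. Its lithium enolate (LiN(SiMe3)2, THF, −78 °C) adds to 4-(benzyloxy)-3-methoxybenzaldehyde anti to the benzyl group, giving the aldol adduct F7. CF3CO2H in CH2Cl2 ionises the carbinol, and Friedel–Crafts attack of the only tethered ring closes ring B with the aryl group trans, giving the all-trans tetralin lactone bis(benzyl ether) F8. Hydrogenolysis (H2, Pd/C) gives the diphenol lactone F9, and LiAlH4 in THF reduces F9 to 13. The regiochemistry and the absolute configuration rest on established reactions; the cost is about ten operations.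

**Step 7.**
- What may go wrong: the reduction may stall at the lactol stage through formation of insoluble aluminium phenoxides, and the free-phenol dihydronaphthalene may aromatise in air or ionise as a p-hydroxycinnamyl alcohol during work-up.
- Fallback (sets out from 11 and comes back at 13): the phenols of 11 are silylated (tBuMe2SiCl, imidazole, DMF) to the bis(silyl ether) dilactone F10. iBu2AlH reduction gives the bis(silyl ether) allylic diol F11. The directed hydrogenation of step 8 is run on F11 to give the bis(silyl ether) tetralin diol F12, and Bu4NF in THF releases 13. The phenols stay masked through both sensitive stages.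

**Step 8.**
- What may go wrong: the catalyst may be inhibited by tight binding of the 1,4-diol, the allylic alcohol may isomerise or ionise under the acidic iridium hydride, or facial selectivity may be poor if the allylic hydroxyl, which can reach either face, directs the addition.

## Further compounds

F1 | step 6 | 3-(4-hydroxy-3,5-dimethoxyphenyl)propanoic acid | COc1cc(CCC(=O)O)cc(OC)c1O
F2 | step 6 | 3-[4-(benzyloxy)-3,5-dimethoxyphenyl]propanoic acid | COc1cc(CCC(=O)O)cc(OC)c1OCc1ccccc1
F3 | step 6 | (S)-4-benzyl-3-{3-[4-(benzyloxy)-3,5-dimethoxyphenyl]propanoyl}oxazolidin-2-one | COc1cc(CCC(=O)N2[C@@H](Cc3ccccc3)COC2=O)cc(OC)c1OCc1ccccc1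
F4 | step 6 | tert-butyl (R)-4-[4-(benzyloxy)-3,5-dimethoxyphenyl]-3-[(S)-4-benzyl-2-oxooxazolidine-3-carbonyl]butanoate | COc1cc(C[C@H](CC(=O)OC(C)(C)C)C(=O)N2[C@@H](Cc3ccccc3)COC2=O)cc(OC)c1OCc1ccccc1
F5 | step 6 | tert-butyl (R)-4-[4-(benzyloxy)-3,5-dimethoxyphenyl]-3-(hydroxymethyl)butanoate | COc1cc(C[C@H](CC(=O)OC(C)(C)C)CO)cc(OC)c1OCc1ccccc1
F6 | step 6 | (R)-4-[4-(benzyloxy)-3,5-dimethoxybenzyl]dihydrofuran-2(3H)-one | COc1cc(C[C@@H]2CC(=O)OC2)cc(OC)c1OCc1ccccc1
F7 | step 6 | (3S,4R)-4-[4-(benzyloxy)-3,5-dimethoxybenzyl]-3-{[4-(benzyloxy)-3-methoxyphenyl](hydroxy)methyl}dihydrofuran-2(3H)-one, carbinol epimers | COc1cc(C[C@H]2COC(=O)[C@@H]2C(O)c2ccc(OCc3ccccc3)c(OC)c2)cc(OC)c1OCc1ccccc1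
F8 | step 6 | all-trans 1-aryltetralin 2,3-lactone (carbonyl on C2, OCH2 on C3) with both phenols as benzyl ethers, C1 to C3 configured as in 13 | COc1cc([C@H]2c3c(cc(OC)c(OCc4ccccc4)c3OC)C[C@H]3COC(=O)[C@H]23)ccc1OCc1ccccc1
F9 | step 6 | all-trans 7-hydroxy-1-(4-hydroxy-3-methoxyphenyl)-6,8-dimethoxytetralin 2,3-lactone (carbonyl on C2, OCH2 on C3), C1 to C3 configured as in 13 | COc1cc([C@H]2c3c(cc(OC)c(O)c3OC)C[C@H]3COC(=O)[C@H]23)ccc1O
F10 | step 7 | bis(tert-butyldimethylsilyl ether) of dilactone 11 | COc1cc([C@H]2c3c(cc(OC)c(O[Si](C)(C)C(C)(C)C)c3OC)C=C3C(=O)OC(c4ccccc4)C(c4ccccc4)OC(=O)[C@H]23)ccc1O[Si](C)(C)C(C)(C)C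
F11 | step 7 | bis(tert-butyldimethylsilyl ether) of allylic diol 12 | COc1cc([C@H]2c3c(cc(OC)c(O[Si](C)(C)C(C)(C)C)c3OC)C=C(CO)[C@@H]2CO)ccc1O[Si](C)(C)C(C)(C)C
F12 | step 7 | bis(tert-butyldimethylsilyl ether) of 13 | COc1cc([C@H]2c3c(cc(OC)c(O[Si](C)(C)C(C)(C)C)c3OC)C[C@@H](CO)[C@@H]2CO)ccc1O[Si](C)(C)C(C)(C)C
A1 | alternative 1 | [4-(benzyloxy)-3-methoxyphenyl][3-(benzyloxy)-2,4-dimethoxy-6-methylphenyl]methanone | COc1cc(C(=O)c2c(C)cc(OC)c(OCc3ccccc3)c2OC)ccc1OCc1ccccc1
A2 | alternative 1 | dimenthyl fumarate (one enantiomer; menthyl hand not drawn here or in A3) | O=C(/C=C/C(=O)OC1CC(C)CCC1C(C)C)OC1CC(C)CCC1C(C)C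
A3 | alternative 1 | 1-hydroxy-1-aryltetralin trans-2,3-dimenthyl diester, hydroxyl cis to the C2 ester, phenols as benzyl ethers | COc1cc([C@@]2(O)c3c(cc(OC)c(OCc4ccccc4)c3OC)C[C@@H](C(=O)OC5CC(C)CCC5C(C)C)[C@@H]2C(=O)OC5CC(C)CCC5C(C)C)ccc1OCc1ccccc1
A4 | alternative 2 | 2-formyl-3-(4-hydroxy-3,5-dimethoxybenzyl)butane-1,4-diyl bis(pivalate), the two centres configured as C2 and C3 of 13 | COc1cc(C[C@@H](COC(=O)C(C)(C)C)[C@@H](C=O)COC(=O)C(C)(C)C)cc(OC)c1O
A5 | alternative 2 | guaiacol, 2-methoxyphenol | COc1ccccc1O
A6 | alternative 2 | bis(pivalate) of 13 at the two primary hydroxyls | COc1cc([C@H]2c3c(cc(OC)c(O)c3OC)C[C@@H](COC(=O)C(C)(C)C)[C@@H]2COC(=O)C(C)(C)C)ccc1O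
A7 | alternative 3 | tributyl{3-[4-(benzyloxy)-3-methoxyphenyl]-4,5-bis[(benzyloxy)methyl]cyclohex-1-en-1-yl}stannane, the three centres configured as C1, C2 and C3 of 13 | COc1cc([C@H]2C=C([Sn](CCCC)(CCCC)CCCC)C[C@@H](COCc3ccccc3)[C@@H]2COCc2ccccc2)ccc1OCc1ccccc1
A8 | alternative 3 | 4-chloro-2,3-dimethoxycyclobut-2-en-1-one | COC1=C(OC)C(Cl)C1=O
A9 | alternative 3 | 8-hydroxy-6,7-dimethoxy-1-aryltetralin with benzyl-protected carbinols and pendant phenol, C1 to C3 configured as in 13 | COc1cc([C@H]2c3c(cc(OC)c(OC)c3O)C[C@@H](COCc4ccccc4)[C@@H]2COCc2ccccc2)ccc1OCc1ccccc1
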